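# The target by aryne insertion into an α-benzyloxycinnamic acid: synthesis design

Compound numbers refer to the route and the compound list below; 18 is the target.

## The problem

The target (18) is a flavonol. Ring A, with oxygens at C5 and C7, is fused through C4a–C8a to the 4-pyranone ring C, which carries a hydroxyl at C3 and the 4-hydroxy-3-methoxyphenyl ring B at C2. The target has no stereocentre. The plan creates C2 and C3 transiently in a flavanone, and since dehydrogenation removes both, neither needs control. The real task is telling five oxygens apart: O3' stays a methyl ether, O7 alone becomes a sulfate monoester, and O3, O5 and O4' end as free hydroxyls. The aryl sulfate is the fragile group, being ionic and hydrolysed by acid, so it must be introduced late and followed only by neutral operations. The free polyphenol is sensitive to base and air and is best unveiled last. The 5-OH is hydrogen-bonded to the C4 carbonyl and is the poorest nucleophile, so O5 and O7 can share one acid-labile group. O3 and O4' then need a group that survives acid and leaves by hydrogenolysis after sulfation. The feature that opens the key step lies on ring A: C8a bears the ring oxygen O1, the neighbouring C4a bears the acyl carbon C4, and the C5 oxygen sits directly beside C4a. This is the ortho-acylphenol pattern that arises when a carboxylate adds to the far carbon of a 3-alkoxybenzyne and its acyl group shifts to the carbanion next to the alkoxy group. The C3 oxygen and ring B can be carried in on the acid as an α-alkoxycinnamic acid.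

## Retrosynthesis

**18 ⇒ 16 (via 17).** The two O–CH2Ph bonds at O3 and O4' are cut last. Hydrogenolysis is neutral and leaves an aryl sulfate salt intact, whereas any acid-labile group removed at this stage would take the sulfate with it. The precursor 16 is the sodium salt of the dibenzyl ether. The forward step must debenzylate without saturating C2=C3, then protonate the salt cold.

**16 ⇒ 15.** The O7–S bond is cut. In 15 only the 5- and 7-hydroxyls are free, and the chelated 5-OH does not compete, so sulfation needs no further differentiation. Sulfating a fully deprotected flavonol would instead pit O7 against O4' and O3.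

**15 ⇒ 14 ⇒ 13.** The two methoxymethyl acetals are cut (15 ⇒ 14), then C2=C3 is returned to the flavanone level (14 ⇒ 13). Placing the dehydrogenation before acetal cleavage keeps the electron-rich ring A masked while an oxidant is present. The forward steps must oxidise both diastereomers of 13 alike and remove the acetals without touching the benzyl ethers.

**13 ⇒ 6 + 10 (key disconnection).** Three bonds are cut at once: O1–C8a, C4–C4a and O1–C2. This removes ring C and divides the molecule into a ring A aryne precursor, the 2-(trimethylsilyl)aryl triflate 6, and acid 10, which carries ring B, C2, C3 with its oxygen, and C4. A chalcone-based cut would need C-acylation of ring A and a separate oxidation to install O3; here the C3 oxygen is already in the acid. The forward reaction must add the carboxylate oxygen to the aryne carbon remote from the C5 oxygen, move the acyl group to the carbanion, and close ring C by oxa-Michael addition within chalcone 12.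

**6 ⇒ 3 ⇒ 2 ⇒ 1.** The C–Si and O–Tf bonds of 6 go back to bromophenol 3 through aryl silyl ether 4 and lithium phenoxide 5 (bromine–lithium exchange, retro-Brook shift, triflation). The C–Br bond of 3 goes back to phenol 2, and the acetals of 2 to phloroglucinol (1). The bromination must go ortho to the free hydroxyl and not para.

**10 ⇒ 7 + 8.** The C2=C3 bond of the acid is cut by a Claisen-type condensation into O-benzylvanillin (7) and methyl benzyloxyacetate (8), both catalogue compounds, via ester 9. The geometry of the alkene is of no consequence because the oxa-Michael step and the later dehydrogenation erase it.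

## Roads not taken

**Alternative 1: intramolecular ester Wittig closure of ring C.** The cut is C2=C3. In keto-phosphorane A1, the ylide carbon (C3) attacks the neighbouring aryl vanillate carbonyl (C2), and loss of triphenylphosphine oxide gives flavone A2.
- Merits: the conditions are neutral and thermal. The flavone oxidation level is reached directly, so no dehydrogenation is needed. Ring A regiochemistry is trivial because it derives from C-acylation of a symmetrical arene. No aryne and no regioselective bromination are involved, and in these respects this road is safer than the chosen one.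
- Weak points: A2 has hydrogen at C3. The C3 oxygen would have to be added afterwards by oxidation of the flavone C3 position and then benzylated so that sulfation stays O7-selective. That is at least two extra steps on an advanced intermediate. A1 itself takes several steps (C-acylation, α-halogenation, phosphonium salt and ylide formation, esterification of a hindered phenol).
- Comparison: against its reliability, the chosen plan sets convergence. Ring C, three bonds and the C3 oxygen arrive in one operation from two fragments of three steps or fewer.

**Alternative 2: aromatising Dieckmann-type closure of ring A at C6–C7.** Ring C is built first as the fully substituted pyranone A3. LiN(SiMe3)2 enolises its acetyl group, the methyl carbon attacks the ester of the acetate arm, and tautomerisation gives A4.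
- Merits: A4 has the same structure as 15, the sulfation substrate. This road therefore needs no ring A protecting groups, no acetal cleavage and no dehydrogenation, and the aromatisation is strongly driven. In end-game economy it is better than the chosen plan.
- Weak points: the cost moves into A3, a 4-pyranone with four different substituents, whose assembly would be longer than the whole chosen route up to 15. The methylene of the acetate arm is more acidic than the acetyl methyl, so a dianion is needed. The pyranone is also open to ring-opening by strong bases.
- Comparison: the chosen plan spends three protecting-group steps but starts from 1, 7 and 8.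

**Alternative 3: carbene-catalysed benzoin closure of ring C at C3–C4.** A triazolium-derived N-heterocyclic carbene with DBU converts one aldehyde of dialdehyde A5 into an acyl anion equivalent that adds to the other, giving acyloin A6.
- Merits: the reaction is catalytic and mild, the C3 oxygen is installed at the right level, and ring A regiochemistry is trivial.
- Weak points: the aldehyde that must become the donor is the aryl aldehyde, which is flanked by two ortho oxygens and very electron-rich, hence the slower to add the carbene. If the enolisable α-aryloxy aldehyde reacts first, the ring closes with the carbonyl at C3 and the hydroxyl at C4, the wrong way round. A5 contains a fragile α-aryl-α-aryloxy acetaldehyde. A6 still needs dehydrogenation, and its free 3-OH needs benzylation before sulfation.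
- Comparison: this road forms one bond in its key step where the chosen one forms three, and the end game is longer than from 13.

Key step: step 5

Assumption: the target is drawn as the free hydrogen sulfate; because aryl hydrogen sulfates hydrolyse autocatalytically, the sulfate is carried as its sodium salt and protonated only in the last operation, cold and just before isolation.

## Route

Step 1
Reactants: 1 phloroglucinol
Product: 2 3,5-bis(methoxymethoxy)phenol
Conditions: MOMCl (2.0 equiv), i-Pr2NEt, DMF, 0 °C → rt; chromatography
Reagents that add atoms: chloromethyl methyl ether, COCCl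
Why: Statistical O-alkylation of a symmetrical triol with an α-chloro ether (Williamson-type acetal formation); the bis-ether is separated from mono- and tris-ethers, so a modest yield is accepted on the cheapest material of the route.

Step 2
Reactants: 2 3,5-bis(methoxymethoxy)phenol
Product: 3 2-bromo-3,5-bis(methoxymethoxy)phenol
Conditions: NBS (1.0 equiv), CH2Cl2, −78 → −40 °C
Reagents that add atoms: N-bromosuccinimide, O=C1CCC(=O)N1Br
Why: Electrophilic aromatic bromination; the two equivalent positions ortho to the free hydroxyl should be preferred over the single para position, which is flanked by both acetal groups, and hydrogen bonding of the phenol to the reagent in a non-polar solvent works in the same direction.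

Step 3
Reactants: 3 2-bromo-3,5-bis(methoxymethoxy)phenol
Product: 6 3,5-bis(methoxymethoxy)-2-(trimethylsilyl)phenyl trifluoromethanesulfonate, via aryl trimethylsilyl ether 4 (not isolated), via lithium 2-silylphenoxide 5 (not isolated)
Conditions: HMDS, THF, 70 °C, then evaporate; n-BuLi, THF, −78 °C; Tf2O, −78 °C
Reagents that add atoms: hexamethyldisilazane, C[Si](C)(C)N[Si](C)(C)C; trifluoromethanesulfonic anhydride, O=S(=O)(OS(=O)(=O)C(F)(F)F)C(F)(F)F
Why: O-silylation, bromine–lithium exchange and 1,3 O→C silyl migration (retro-Brook rearrangement) give phenoxide 5, which is triflated at low temperature faster than the acetals can be activated; this is the standard way from 2-bromophenols to 2-silylaryl triflates.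

Step 4
Reactants: 7 4-(benzyloxy)-3-methoxybenzaldehyde (O-benzylvanillin); 8 methyl 2-(benzyloxy)acetate
Product: 10 (Z)-2-(benzyloxy)-3-[4-(benzyloxy)-3-methoxyphenyl]acrylic acid, via methyl (Z)-acrylate 9 (not isolated)
Conditions: NaOMe, MeOH, reflux; then NaOH (aq), reflux; then HCl (aq) to pH 2, recrystallise
Reagents that add atoms: sodium hydroxide, [Na+].[OH-]
Why: Claisen-type condensation of the alkoxyacetate enolate with a non-enolisable aldehyde, E1cB dehydration to the more stable Z-alkene (aryl trans to the ester) and saponification in the same pot; the alkene geometry is not carried into the target.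

Step 5
Reactants: 6 3,5-bis(methoxymethoxy)-2-(trimethylsilyl)phenyl trifluoromethanesulfonate; 10 (Z)-2-(benzyloxy)-3-[4-(benzyloxy)-3-methoxyphenyl]acrylic acid
Product: 13 3-(benzyloxy)-2-[4-(benzyloxy)-3-methoxyphenyl]-5,7-bis(methoxymethoxy)chroman-4-one (racemic 2,3-trans/2,3-cis mixture), via 3,5-bis(methoxymethoxy)benzyne 11 (not isolated), via 2'-hydroxychalcone phenoxide 12 (not isolated)
Conditions: 6 (1.5 equiv), CsF (4 equiv), THF, 125 °C, sealed tube
Reagents that add atoms: none
Why: Fluoride removes the silyl group of 6 and triflate leaves to give aryne 11; the cesium carboxylate of 10 adds through oxygen at the aryne carbon remote from the neighbouring methoxymethoxy group, because the carbanion then develops beside that inductively withdrawing oxygen. The aryl anion attacks the adjacent ester carbonyl through a four-membered transition state and the adduct collapses with C–O cleavage, an anionic Fries-type 1,3 O→C acyl shift that gives the phenoxide of chalcone 12 with O1–C8a and C4–C4a in place. The closest known reaction type is the fluoride-induced insertion of arynes into the C–O bond of carboxylic acids, which with α,β-unsaturated acids is known to run on to chroman-4-ones. Ring C closes by 6-endo-trig oxa-Michael addition of the phenoxide to the enone (O1–C2), helped by the 6'-alkoxy group, which twists the aryl ketone and disfavours the open chalcone. C2 and C3 form without external control; enolate protonation and equilibration at C3 should favour the 2,3-trans isomer, but either is acceptable because step 6 removes both centres. The step needs regioselective carboxylate addition, secured by the alkoxy group next to the aryne; acyl transfer faster than protonation of the aryl anion, secured by the high temperature and by holding the acid as its carboxylate; and attack at the acyl carbon, not the β-carbon, secured by the α-benzyloxy group, which makes the β-position less electrophilic. Methoxymethyl and benzyl ethers are inert to CsF.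

Step 6
Reactants: 13 3-(benzyloxy)-2-[4-(benzyloxy)-3-methoxyphenyl]-5,7-bis(methoxymethoxy)chroman-4-one
Product: 14 3-(benzyloxy)-2-[4-(benzyloxy)-3-methoxyphenyl]-5,7-bis(methoxymethoxy)-4H-chromen-4-one
Conditions: DDQ (1.5 equiv), 1,4-dioxane, 100 °C
Reagents that add atoms: none
Why: Quinone dehydrogenation of a flavanone to a flavone: hydride is abstracted from C2, which is benzylic to the electron-rich ring B and α to O1, and loss of the acidic C3 proton follows, so both diastereomers converge; unactivated benzyl ethers and the acetals tolerate neutral DDQ.

Step 7
Reactants: 14 3-(benzyloxy)-2-[4-(benzyloxy)-3-methoxyphenyl]-5,7-bis(methoxymethoxy)-4H-chromen-4-one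
Product: 15 3-(benzyloxy)-2-[4-(benzyloxy)-3-methoxyphenyl]-5,7-dihydroxy-4H-chromen-4-one
Conditions: HCl (3 M aq), MeOH/THF, 55 °C
Reagents that add atoms: none
Why: Acid-catalysed acetal exchange removes both methoxymethyl groups (the one at O5 is assisted by the C4 carbonyl); benzyl ethers and the flavone core are stable to dilute acid.

Step 8
Reactants: 15 3-(benzyloxy)-2-[4-(benzyloxy)-3-methoxyphenyl]-5,7-dihydroxy-4H-chromen-4-one
Product: 16 sodium 3-(benzyloxy)-2-[4-(benzyloxy)-3-methoxyphenyl]-5-hydroxy-4-oxo-4H-chromen-7-yl sulfate
Conditions: SO3·pyridine (3 equiv), pyridine, rt; then NaHCO3 (aq); C18 reversed-phase chromatography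
Reagents that add atoms: sulfur trioxide–pyridine complex, O=S(=O)([O-])[n+]1ccccc1; sodium hydrogen carbonate, [Na+].OC([O-])=O
Why: O-sulfation of a phenol with an amine–SO3 complex; the 7-OH is the most acidic and unhindered hydroxyl, the 5-OH is locked in a hydrogen bond to the C4 carbonyl, and O3 and O4' are benzylated, so only O7 should react.

Step 9
Reactants: 16 sodium 3-(benzyloxy)-2-[4-(benzyloxy)-3-methoxyphenyl]-5-hydroxy-4-oxo-4H-chromen-7-yl sulfate
Product: 18 3,5-dihydroxy-2-(4-hydroxy-3-methoxyphenyl)-4-oxo-4H-chromen-7-yl hydrogen sulfate, via the target's sodium salt 17 (not isolated)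
Conditions: H2 (1 atm), 10% Pd/C, MeOH, rt; filter; then HCl (1.0 equiv, aq), 0 °C; C18 cartridge (water wash, MeOH elution); lyophilise
Reagents that add atoms: none
Why: Catalytic hydrogenolysis cleaves the enol and aryl benzyl ethers under neutral conditions that leave the aryl sulfate salt, the methyl ether and the conjugated C2=C3 bond untouched; brief cold protonation and desalting then give the free acid form.

## Compound list

1 | phloroglucinol (benzene-1,3,5-triol) | Oc1cc(O)cc(O)c1 | starting material
2 | 3,5-bis(methoxymethoxy)phenol | COCOc1cc(O)cc(OCOC)c1 | intermediate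
3 | 2-bromo-3,5-bis(methoxymethoxy)phenol | COCOc1cc(O)c(Br)c(OCOC)c1 | intermediate
4 | [2-bromo-3,5-bis(methoxymethoxy)phenoxy]trimethylsilane | COCOc1cc(O[Si](C)(C)C)c(Br)c(OCOC)c1 | intermediate
5 | lithium 3,5-bis(methoxymethoxy)-2-(trimethylsilyl)phenolate | COCOc1cc([O-])c([Si](C)(C)C)c(OCOC)c1.[Li+] | intermediate
6 | 3,5-bis(methoxymethoxy)-2-(trimethylsilyl)phenyl trifluoromethanesulfonate | COCOc1cc(OCOC)c([Si](C)(C)C)c(OS(=O)(=O)C(F)(F)F)c1 | intermediate
7 | 4-(benzyloxy)-3-methoxybenzaldehyde (O-benzylvanillin) | COc1cc(C=O)ccc1OCc1ccccc1 | starting material
8 | methyl 2-(benzyloxy)acetate | COC(=O)COCc1ccccc1 | starting material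
9 | methyl (Z)-2-(benzyloxy)-3-[4-(benzyloxy)-3-methoxyphenyl]acrylate | COC(=O)/C(OCc1ccccc1)=C/c1ccc(OCc2ccccc2)c(OC)c1 | intermediate
10 | (Z)-2-(benzyloxy)-3-[4-(benzyloxy)-3-methoxyphenyl]acrylic acid | COc1cc(/C=C(\OCc2ccccc2)C(=O)O)ccc1OCc1ccccc1 | intermediate
11 | 3,5-bis(methoxymethoxy)benzyne (1,2-didehydro-3,5-bis(methoxymethoxy)benzene) | COCOC1=CC(OCOC)=CC#C1 | intermediate
12 | (Z)-2-(benzyloxy)-3-[4-(benzyloxy)-3-methoxyphenyl]-1-[2-hydroxy-4,6-bis(methoxymethoxy)phenyl]prop-2-en-1-one (present as its cesium phenoxide) | COCOc1cc(O)c(C(=O)/C(OCc2ccccc2)=C/c2ccc(OCc3ccccc3)c(OC)c2)c(OCOC)c1 | intermediate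
13 | 3-(benzyloxy)-2-[4-(benzyloxy)-3-methoxyphenyl]-5,7-bis(methoxymethoxy)chroman-4-one (racemic, 2,3-trans and 2,3-cis mixture) | COCOc1cc(OCOC)c2c(c1)OC(c1ccc(OCc3ccccc3)c(OC)c1)C(OCc1ccccc1)C2=O | intermediate
14 | 3-(benzyloxy)-2-[4-(benzyloxy)-3-methoxyphenyl]-5,7-bis(methoxymethoxy)-4H-chromen-4-one | COCOc1cc(OCOC)c2c(=O)c(OCc3ccccc3)c(-c3ccc(OCc4ccccc4)c(OC)c3)oc2c1 | intermediate
15 | 3-(benzyloxy)-2-[4-(benzyloxy)-3-methoxyphenyl]-5,7-dihydroxy-4H-chromen-4-one | COc1cc(-c2oc3cc(O)cc(O)c3c(=O)c2OCc2ccccc2)ccc1OCc1ccccc1 | intermediate
16 | sodium 3-(benzyloxy)-2-[4-(benzyloxy)-3-methoxyphenyl]-5-hydroxy-4-oxo-4H-chromen-7-yl sulfate | COc1cc(-c2oc3cc(OS(=O)(=O)[O-])cc(O)c3c(=O)c2OCc2ccccc2)ccc1OCc1ccccc1.[Na+] | intermediate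
17 | sodium 3,5-dihydroxy-2-(4-hydroxy-3-methoxyphenyl)-4-oxo-4H-chromen-7-yl sulfate | COc1cc(-c2oc3cc(OS(=O)(=O)[O-])cc(O)c3c(=O)c2O)ccc1O.[Na+] | intermediate
18 | 3,5-dihydroxy-2-(4-hydroxy-3-methoxyphenyl)-4-oxo-4H-chromen-7-yl hydrogen sulfate | COc1cc(-c2oc3cc(OS(=O)(=O)O)cc(O)c3c(=O)c2O)ccc1O | target

## Step count and risk

Total steps: 9. Longest linear sequence: 8 steps (1, 2, 3, 5, 6, 7, 8, 9, from phloroglucinol); the acid branch contributes step 4.

**Step 5 (key step).**
- What may go wrong: the aryl anion may be protonated before the acyl group migrates, which stops the reaction at simple O-arylation. The carbanion may add to the β-carbon of the acrylate instead of the carbonyl carbon. Ring closure may stay incomplete because the α-benzyloxy group makes the enone a poorer Michael acceptor.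
- Fallback: the same aryl anion is generated without an aryne and without a proton source. Bromophenol 3 and acid 10 are esterified (EDC·HCl, DMAP, CH2Cl2) to 2-bromo-3,5-bis(methoxymethoxy)phenyl (Z)-2-(benzyloxy)-3-[4-(benzyloxy)-3-methoxyphenyl]acrylate F1. Bromine–lithium exchange (t-BuLi, THF, −100 °C) then triggers the anionic Fries rearrangement to chalcone 12, and warming with NaOAc in EtOH closes it to 13, where the route is rejoined.

**Step 2.**
- What may go wrong: bromination para to the hydroxyl, or double bromination of the very electron-rich ring. This would carry the wrong substitution pattern into the aryne.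
- Fallback: the silyl group is placed by directed ortho-metalation instead of by electrophilic substitution. Phenol 2 and isopropyl isocyanate (Et3N cat.) give 3,5-bis(methoxymethoxy)phenyl N-isopropylcarbamate F2. N-silylation (TBSOTf, TMEDA), lithiation between the carbamate and the neighbouring acetal oxygen (n-BuLi, −78 °C), TMSCl quench and mild acidic work-up give 3,5-bis(methoxymethoxy)-2-(trimethylsilyl)phenyl N-isopropylcarbamate F3. Carbamate cleavage (Et2NH, DBU, MeCN) and triflation with PhNTf2 in the same pot give 6, bypassing steps 2 and 3.

**Step 6.**
- What may go wrong: slow hydride abstraction, partial acetal loss caused by the acidic hydroquinone by-product, oxidative attack on the benzyl ethers on prolonged heating, and failure of any ring-opened chalcone to converge.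
- Fallback: the order of operations is reversed. Flavanone 13 is first freed of its acetals (HCl, MeOH) to 3-(benzyloxy)-2-[4-(benzyloxy)-3-methoxyphenyl]-5,7-dihydroxychroman-4-one F4. This is then dehydrogenated with catalytic I2 in DMSO at 120 °C, the iodination–elimination method used for 5,7-dihydroxyflavanones and their open chalcones. The route is rejoined at 15.

**Step 8.**
- What may go wrong: incomplete sulfation or over-sulfation, poor separation of the ionic product from pyridinium salts that would then poison the palladium catalyst, and hydrolysis of the sulfate during handling.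
- Fallback: the sulfate is introduced as a neutral, chromatographable diester. Diol 15 with 2,2,2-trichloroethyl chlorosulfate (Et3N, DMAP, THF) gives 3-(benzyloxy)-2-[4-(benzyloxy)-3-methoxyphenyl]-5-hydroxy-4-oxo-4H-chromen-7-yl 2,2,2-trichloroethyl sulfate F5. Pd/C with HCO2NH4 in MeOH removes the trichloroethyl group reductively and both benzyl ethers by transfer hydrogenolysis. This gives ammonium 3,5-dihydroxy-2-(4-hydroxy-3-methoxyphenyl)-4-oxo-4H-chromen-7-yl sulfate F6, which is protonated cold as in step 9 to reach 18.

## Further compounds

F1 | step 5 | 2-bromo-3,5-bis(methoxymethoxy)phenyl (Z)-2-(benzyloxy)-3-[4-(benzyloxy)-3-methoxyphenyl]acrylate | COCOc1cc(OCOC)c(Br)c(OC(=O)/C(OCc2ccccc2)=C/c2ccc(OCc3ccccc3)c(OC)c2)c1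
F2 | step 2 | 3,5-bis(methoxymethoxy)phenyl N-isopropylcarbamate | COCOc1cc(OCOC)cc(OC(=O)NC(C)C)c1
F3 | step 2 | 3,5-bis(methoxymethoxy)-2-(trimethylsilyl)phenyl N-isopropylcarbamate | COCOc1cc(OCOC)c([Si](C)(C)C)c(OC(=O)NC(C)C)c1
F4 | step 6 | 3-(benzyloxy)-2-[4-(benzyloxy)-3-methoxyphenyl]-5,7-dihydroxychroman-4-one (racemic diastereomer mixture) | COc1cc(C2Oc3cc(O)cc(O)c3C(=O)C2OCc2ccccc2)ccc1OCc1ccccc1
F5 | step 8 | 3-(benzyloxy)-2-[4-(benzyloxy)-3-methoxyphenyl]-5-hydroxy-4-oxo-4H-chromen-7-yl 2,2,2-trichloroethyl sulfate | COc1cc(-c2oc3cc(OS(=O)(=O)OCC(Cl)(Cl)Cl)cc(O)c3c(=O)c2OCc2ccccc2)ccc1OCc1ccccc1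
F6 | step 8 | ammonium 3,5-dihydroxy-2-(4-hydroxy-3-methoxyphenyl)-4-oxo-4H-chromen-7-yl sulfate | COc1cc(-c2oc3cc(OS(=O)(=O)[O-])cc(O)c3c(=O)c2O)ccc1O.[NH4+]
A1 | alternative 1 | 3,5-bis(methoxymethoxy)-2-[2-(triphenyl-λ5-phosphanylidene)acetyl]phenyl 4-(benzyloxy)-3-methoxybenzoate | COCOc1cc(OCOC)c(C(=O)C=P(c2ccccc2)(c2ccccc2)c2ccccc2)c(OC(=O)c2ccc(OCc3ccccc3)c(OC)c2)c1
A2 | alternative 1 | 2-[4-(benzyloxy)-3-methoxyphenyl]-5,7-bis(methoxymethoxy)-4H-chromen-4-one | COCOc1cc(OCOC)c2c(=O)cc(-c3ccc(OCc4ccccc4)c(OC)c3)oc2c1
A3 | alternative 2 | methyl 2-{3-acetyl-5-(benzyloxy)-6-[4-(benzyloxy)-3-methoxyphenyl]-4-oxo-4H-pyran-2-yl}acetate | COC(=O)Cc1oc(-c2ccc(OCc3ccccc3)c(OC)c2)c(OCc2ccccc2)c(=O)c1C(C)=O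
A4 | alternative 2 | 3-(benzyloxy)-2-[4-(benzyloxy)-3-methoxyphenyl]-5,7-dihydroxy-4H-chromen-4-one | COc1cc(-c2oc3cc(O)cc(O)c3c(=O)c2OCc2ccccc2)ccc1OCc1ccccc1
A5 | alternative 3 | 2-{1-[4-(benzyloxy)-3-methoxyphenyl]-2-oxoethoxy}-4,6-bis(methoxymethoxy)benzaldehyde (racemic) | COCOc1cc(OCOC)c(C=O)c(OC(C=O)c2ccc(OCc3ccccc3)c(OC)c2)c1
A6 | alternative 3 | 2-[4-(benzyloxy)-3-methoxyphenyl]-3-hydroxy-5,7-bis(methoxymethoxy)chroman-4-one (diastereomer mixture) | COCOc1cc(OCOC)c2c(c1)OC(c1ccc(OCc3ccccc3)c(OC)c1)C(O)C2=O
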